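**Retrosynthetic overview**

1. The target is cut back by removing the ring A C3 chlorine (the only aromatic C–H left in the depside) and two benzyl ethers, then at the depside ester bond between the ring B C4 oxygen and the ring A carbonyl. This gives a ring B phenol and 2,4-bis(benzyloxy)-3,6-dimethylbenzoic acid, the latter from atraric acid.
2. In ring B the C6 methyl and the C1 methoxycarbonyl sit on neighbouring carbons, and C1 is flanked on its other side by the C2 methoxy group. Both C–C bonds are therefore cut together, back to a ring B C1–C6 aryne (from the C1,C6-dibromide), MeMgCl and ClCO2Me.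
3. The dibromide comes from 2,4-dihydroxy-3-methylbenzaldehyde by 4-O-methylation, reduction of CHO to CH3, dibromination and O-benzylation.
4. No ring is constructed; both benzene rings are bought. Ring B is elaborated first (steps 1–6), the ring A acid is made in parallel (steps 7–8), and the two are joined and finished (steps 9–11).

Key step: step 5

Remark on the chemistry: ring B is numbered from the ester-bearing carbon (C1 CO2Me, C2 OMe, C3 CH3, C4 O-acyl, C5 CH3, C6 CH3). Ring A is numbered as in the target name (C1 carbonyl-bearing, C2 CH3, C3 Cl, C4 OH, C5 CH3, C6 OH). The target has no stereocentre, so no configuration has to be set.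

**Route**

Step 1
Reactants: 1 2,4-dihydroxy-3-methylbenzaldehyde
Product: 2 2-hydroxy-4-methoxy-3-methylbenzaldehyde
Conditions: MeI (1.1 equiv), K2CO3 (1.1 equiv), acetone, reflux
Reagents that add atoms: iodomethane, CI
Why: Williamson etherification that should be selective for the 4-hydroxyl, because the 2-hydroxyl is held in a hydrogen bond to the formyl oxygen and is the less acidic and less nucleophilic of the two.

Step 2
Reactants: 2 2-hydroxy-4-methoxy-3-methylbenzaldehyde
Product: 4 3-methoxy-2,6-dimethylphenol, via 6-(hydroxymethyl)-3-methoxy-2-methylphenol 3 (not isolated)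
Conditions: H2 (3 bar), 10% Pd/C, AcOH, cat. HCl, rt
Reagents that add atoms: none
Why: Catalytic hydrogenation of the aldehyde to the benzylic alcohol, then acid-assisted hydrogenolysis of its C–O bond, which the ortho hydroxyl and para methoxy groups activate (reduction of an electron-rich benzaldehyde to the methylarene).

Step 3
Reactants: 4 3-methoxy-2,6-dimethylphenol
Product: 6 3,4-dibromo-5-methoxy-2,6-dimethylphenol, via 4-bromo-3-methoxy-2,6-dimethylphenol 5 (not isolated)
Conditions: Br2 (2.3 equiv), AcOH, rt → 50 °C; aq. NaHSO3 work-up
Reagents that add atoms: bromine, BrBr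
Why: Electrophilic aromatic bromination in which the first bromine should enter ring B C1 (para to the hydroxyl, ortho to the methoxy group) and the second the only remaining position, C6, which the ortho and para methyl groups activate, while the HBr formed keeps any ipso bromination of the phenol reversible.

Step 4
Reactants: 6 3,4-dibromo-5-methoxy-2,6-dimethylphenol
Product: 7 1-(benzyloxy)-3,4-dibromo-5-methoxy-2,6-dimethylbenzene (ring B numbering: Br at C1 and C6, OMe at C2, OBn at C4)
Conditions: BnBr (1.3 equiv), K2CO3, DMF, 60 °C
Reagents that add atoms: benzyl bromide, BrCc1ccccc1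
Why: Williamson etherification; in DMF the potassium phenoxide flanked by two methyl groups should still be alkylated at oxygen by the unhindered benzylic bromide.

Step 5
Reactants: 7 1-(benzyloxy)-3,4-dibromo-5-methoxy-2,6-dimethylbenzene, 8 methylmagnesium chloride, 9 methyl chloroformate
Product: 13 methyl 4-(benzyloxy)-2-methoxy-3,5,6-trimethylbenzoate, via 2-bromoarylmagnesium chloride 10 (not isolated), via ring B C1-C6 aryne 11 (not isolated), via C1 arylmagnesium chloride 12 (not isolated)
Conditions: iPrMgCl·LiCl (1.1 equiv), THF, −15 → 0 °C; then MeMgCl (4 equiv), 0 → 50 °C; then cannulated into ClCO2Me (8 equiv), THF, −78 °C → rt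
Reagents that add atoms: methylmagnesium chloride, C[Mg]Cl; methyl chloroformate, COC(=O)Cl
Why: iPrMgCl·LiCl exchanges one bromine (the C1 bromine beside the methoxy group is expected to react first, but either exchange leads on), and on warming the 2-bromoarylmagnesium 10 loses MgBrCl to give the C1–C6 aryne 11. MeMgCl then adds across the strained triple bond, forming the C6–CH3 bond and arylmagnesium 12, which is acylated by methyl chloroformate to form the C1–CO2Me bond. The closest known reaction type is the generation of arynes from 1,2-dihaloarenes with magnesium reagents, addition of a Grignard reagent to the aryne, and electrophilic trapping of the resulting ortho-substituted arylmagnesium. No ring is closed and no stereocentre is formed. The step needs regioselective attack of the methyl group at C6: the inductively withdrawing C2 methoxy group distorts the aryne so that C6 is the more electrophilic carbon and the developing negative charge sits at C1, where it is stabilised inductively and by Mg–O chelation, which should outweigh the small steric bias of the C5 methyl. Completing the exchange cold before the excess MeMgCl is added limits isopropyl transfer to the aryne, and inverse addition into excess chloroformate, together with the two ortho substituents at C1, should stop acylation at the ester.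

Step 6
Reactants: 13 methyl 4-(benzyloxy)-2-methoxy-3,5,6-trimethylbenzoate
Product: 14 methyl 4-hydroxy-2-methoxy-3,5,6-trimethylbenzoate
Conditions: H2 (1 atm), 10% Pd/C, EtOAc/MeOH, rt
Reagents that add atoms: none
Why: Catalytic hydrogenolysis of the benzylic C–O bond frees the C4 phenol; the methyl ester and methyl ether are inert and no reducible halogen remains.

Step 7
Reactants: 15 atraric acid (methyl 2,4-dihydroxy-3,6-dimethylbenzoate)
Product: 16 methyl 2,4-bis(benzyloxy)-3,6-dimethylbenzoate
Conditions: BnBr (2.5 equiv), K2CO3 (3 equiv), DMF, 70 °C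
Reagents that add atoms: benzyl bromide, BrCc1ccccc1
Why: Double Williamson etherification; heating in DMF with excess base and bromide should also alkylate the ester-chelated 2-hydroxyl.

Step 8
Reactants: 16 methyl 2,4-bis(benzyloxy)-3,6-dimethylbenzoate
Product: 17 2,4-bis(benzyloxy)-3,6-dimethylbenzoic acid
Conditions: KOH (10 equiv), DMSO/H2O (5:1), 90 °C; then 1 M HCl
Reagents that add atoms: potassium hydroxide, [K+].[OH-]
Why: Saponification of a doubly ortho-substituted methyl ester, which needs poorly solvated hydroxide in hot aqueous DMSO; the benzyl ethers are stable to base.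

Step 9
Reactants: 17 2,4-bis(benzyloxy)-3,6-dimethylbenzoic acid, 14 methyl 4-hydroxy-2-methoxy-3,5,6-trimethylbenzoate
Product: 19 methyl 4-{[2,4-bis(benzyloxy)-3,6-dimethylbenzoyl]oxy}-2-methoxy-3,5,6-trimethylbenzoate, via mixed trifluoroacetic anhydride 18 (not isolated)
Conditions: (CF3CO)2O (3 equiv), toluene, 0 °C → rt
Reagents that add atoms: none
Why: Trifluoroacetic anhydride-mediated esterification as used for depsides, in which the acid forms mixed anhydride 18, whose electron-rich, doubly ortho-substituted aroyl group ionises readily towards an acylium ion small enough to be captured by the hindered ring B C4 phenol.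

Step 10
Reactants: 19 methyl 4-{[2,4-bis(benzyloxy)-3,6-dimethylbenzoyl]oxy}-2-methoxy-3,5,6-trimethylbenzoate
Product: 20 methyl 4-[(2,4-dihydroxy-3,6-dimethylbenzoyl)oxy]-2-methoxy-3,5,6-trimethylbenzoate
Conditions: H2 (1 atm), 10% Pd/C, EtOAc, rt
Reagents that add atoms: none
Why: Hydrogenolysis of both benzyl ethers under neutral conditions should leave the aryl ester linkage and the methyl ester intact, and it is placed before the chlorination so that no aryl chloride meets Pd/C and hydrogen.

Step 11
Reactants: 20 methyl 4-[(2,4-dihydroxy-3,6-dimethylbenzoyl)oxy]-2-methoxy-3,5,6-trimethylbenzoate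
Product: 21 methyl 4-[(3-chloro-4,6-dihydroxy-2,5-dimethylbenzoyl)oxy]-2-methoxy-3,5,6-trimethylbenzoate (target)
Conditions: SO2Cl2 (1.05 equiv), Et2O, 0 °C → rt
Reagents that add atoms: sulfuryl chloride, O=S(=O)(Cl)Cl
Why: Electrophilic aromatic chlorination of the single unsubstituted aromatic carbon of the molecule, ring A C3, which lies ortho to the C4 hydroxyl and para to the C6 hydroxyl, while the fully substituted ring B and both esters should be untouched by one equivalent of reagent.

**Compound list**

1 | 2,4-dihydroxy-3-methylbenzaldehyde | Cc1c(O)ccc(C=O)c1O | starting material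
2 | 2-hydroxy-4-methoxy-3-methylbenzaldehyde | COc1ccc(C=O)c(O)c1C | intermediate
3 | 6-(hydroxymethyl)-3-methoxy-2-methylphenol | COc1ccc(CO)c(O)c1C | intermediate (not isolated)
4 | 3-methoxy-2,6-dimethylphenol | COc1ccc(C)c(O)c1C | intermediate
5 | 4-bromo-3-methoxy-2,6-dimethylphenol | COc1c(Br)cc(C)c(O)c1C | intermediate (not isolated)
6 | 3,4-dibromo-5-methoxy-2,6-dimethylphenol | COc1c(Br)c(Br)c(C)c(O)c1C | intermediate
7 | 1-(benzyloxy)-3,4-dibromo-5-methoxy-2,6-dimethylbenzene | COc1c(Br)c(Br)c(C)c(OCc2ccccc2)c1C | intermediate
8 | methylmagnesium chloride | C[Mg]Cl | starting material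
9 | methyl chloroformate | COC(=O)Cl | starting material
10 | [4-(benzyloxy)-6-bromo-2-methoxy-3,5-dimethylphenyl]magnesium chloride | COc1c([Mg]Cl)c(Br)c(C)c(OCc2ccccc2)c1C | intermediate (not isolated)
11 | 5-(benzyloxy)-3-methoxy-4,6-dimethylbenzyne (ring B C1–C6 aryne) | COC1=C(C)C(OCc2ccccc2)=C(C)C#C1 | intermediate (not isolated)
12 | [4-(benzyloxy)-2-methoxy-3,5,6-trimethylphenyl]magnesium chloride | COc1c([Mg]Cl)c(C)c(C)c(OCc2ccccc2)c1C | intermediate (not isolated)
13 | methyl 4-(benzyloxy)-2-methoxy-3,5,6-trimethylbenzoate | COC(=O)c1c(C)c(C)c(OCc2ccccc2)c(C)c1OC | intermediate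
14 | methyl 4-hydroxy-2-methoxy-3,5,6-trimethylbenzoate | COC(=O)c1c(C)c(C)c(O)c(C)c1OC | intermediate
15 | atraric acid (methyl 2,4-dihydroxy-3,6-dimethylbenzoate) | COC(=O)c1c(C)cc(O)c(C)c1O | starting material
16 | methyl 2,4-bis(benzyloxy)-3,6-dimethylbenzoate | COC(=O)c1c(C)cc(OCc2ccccc2)c(C)c1OCc1ccccc1 | intermediate
17 | 2,4-bis(benzyloxy)-3,6-dimethylbenzoic acid | OC(=O)c1c(C)cc(OCc2ccccc2)c(C)c1OCc1ccccc1 | intermediate
18 | 2,4-bis(benzyloxy)-3,6-dimethylbenzoic trifluoroacetic anhydride | O=C(OC(=O)C(F)(F)F)c1c(C)cc(OCc2ccccc2)c(C)c1OCc1ccccc1 | intermediate (not isolated)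
19 | methyl 4-{[2,4-bis(benzyloxy)-3,6-dimethylbenzoyl]oxy}-2-methoxy-3,5,6-trimethylbenzoate | COC(=O)c1c(C)c(C)c(OC(=O)c2c(C)cc(OCc3ccccc3)c(C)c2OCc2ccccc2)c(C)c1OC | intermediate
20 | methyl 4-[(2,4-dihydroxy-3,6-dimethylbenzoyl)oxy]-2-methoxy-3,5,6-trimethylbenzoate | COC(=O)c1c(C)c(C)c(OC(=O)c2c(C)cc(O)c(C)c2O)c(C)c1OC | intermediate
21 | methyl 4-[(3-chloro-4,6-dihydroxy-2,5-dimethylbenzoyl)oxy]-2-methoxy-3,5,6-trimethylbenzoate | COC(=O)c1c(C)c(C)c(OC(=O)c2c(C)c(Cl)c(O)c(C)c2O)c(C)c1OC | target

**Step count and risks**

Total: 11 steps. Longest linear sequence: 9 steps (steps 1–6, then 9–11, from compound 1). The ring A acid takes 2 steps (7–8) before the union.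

Steps most likely to fail:

1. Step 5 (aryne methylation–carboxylation). What may go wrong: incomplete loss of magnesium halide from 10; transfer of the isopropyl group or of an arylmagnesium species to the aryne in place of methyl; erosion of the C6 regioselectivity by the neighbouring C5 methyl; double addition to the chloroformate. Fallback without an aryne, setting out from dibromide 7 and coming back at 13: the exchange is run as before to give 10, which is kept at −15 °C and trapped directly with methyl chloroformate 9 to give methyl 4-(benzyloxy)-6-bromo-2-methoxy-3,5-dimethylbenzoate F1. This relies on the methoxy group directing the exchange to the C1 bromine. The remaining C6 bromide is then methylated by Suzuki–Miyaura coupling (methylboronic acid, Pd(OAc)2, SPhos, K3PO4, toluene/H2O, 100 °C), which should give 13.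

2. Step 3 (dibromination). What may go wrong: stalling after the first bromination, because C6 is meta to both oxygens; ipso attack leading to bromodienones and oxidised material. Fallback that needs no dibromide and no aryne, setting out from atraric acid 15 and coming back at 13: Rieche formylation (Cl2CHOCH3, TiCl4, CH2Cl2, 0 °C) at the one free ring carbon gives methyl 3-formyl-4,6-dihydroxy-2,5-dimethylbenzoate F2. Reduction of the formyl group to methyl (H2, 10% Pd/C, AcOH, as in step 2) gives methyl 2,4-dihydroxy-3,5,6-trimethylbenzoate F3. Benzylation of the non-chelated 4-hydroxyl (BnBr, K2CO3, acetone, reflux) gives methyl 4-(benzyloxy)-2-hydroxy-3,5,6-trimethylbenzoate F4. Methylation of the chelated 2-hydroxyl (MeI, K2CO3, DMF, 60 °C) should then give 13.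

3. Step 9 (depside esterification). What may go wrong: slow acyl transfer between two doubly ortho-substituted partners; trifluoroacetylation of the phenol in place of aroylation; partial loss of benzyl groups in the acidic medium. Fallback under basic conditions, setting out from acid 17 and phenol 14 and coming back at 19: the acid is converted with oxalyl chloride and catalytic DMF in CH2Cl2 into 2,4-bis(benzyloxy)-3,6-dimethylbenzoyl chloride F5. The phenol is deprotonated with NaH in THF to sodium 3-methoxy-4-(methoxycarbonyl)-2,5,6-trimethylphenolate F6. The two are combined in THF at rt → 50 °C, which should give 19.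

**Further compounds**

F1 | step 5 | methyl 4-(benzyloxy)-6-bromo-2-methoxy-3,5-dimethylbenzoate | COC(=O)c1c(Br)c(C)c(OCc2ccccc2)c(C)c1OC
F2 | step 3 | methyl 3-formyl-4,6-dihydroxy-2,5-dimethylbenzoate | COC(=O)c1c(C)c(C=O)c(O)c(C)c1O
F3 | step 3 | methyl 2,4-dihydroxy-3,5,6-trimethylbenzoate | COC(=O)c1c(C)c(C)c(O)c(C)c1O
F4 | step 3 | methyl 4-(benzyloxy)-2-hydroxy-3,5,6-trimethylbenzoate | COC(=O)c1c(C)c(C)c(OCc2ccccc2)c(C)c1O
F5 | step 9 | 2,4-bis(benzyloxy)-3,6-dimethylbenzoyl chloride | O=C(Cl)c1c(C)cc(OCc2ccccc2)c(C)c1OCc1ccccc1
F6 | step 9 | sodium 3-methoxy-4-(methoxycarbonyl)-2,5,6-trimethylphenolate | COC(=O)c1c(C)c(C)c([O-])c(C)c1OC.[Na+]
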